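**Retrosynthetic overview** (target numbered as a bicyclo[3.2.1]oct-3-ene-2,8-dione: C1 bridgehead between the two C=O, C4 styryl carbon, C5 bridgehead, C6 resorcinol-bearing, C7 4-hydroxyphenyl-bearing, C8 bridging C=O)
1. Target ⇐ its tetrabenzyl ether; global debenzylation is the last step.
2. Bicycle ⇐ one acyclic keto-diketo ester, folded polyketide-style in one flask: Claisen closure (C1–C8) makes the five-membered ring first, then a bridging aldol condensation (C4–C5) makes the six-membered ring.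
3. Acyclic chain ⇐ β,β′-coupling (C6–C7) of a cinnamaldehyde homoenolate with one enone arm of a symmetric curcuminoid; this catalytic step sets both aryl-bearing stereocentres.
4. Curcuminoid ⇐ 4-(benzyloxy)benzaldehyde + pentane-2,4-dione; enal ⇐ 3,5-bis(benzyloxy)benzaldehyde + formylmethylene ylide.

Assumption: the aminoindanol-derived triazolium salt is taken as whichever antipode gives the (3R,4R) Michael adduct of step 3.

**Step 1**
Reactants: 1 4-(benzyloxy)benzaldehyde (2 equiv); 2 pentane-2,4-dione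
Product: 3 (1E,6E)-1,7-bis[4-(benzyloxy)phenyl]hepta-1,6-diene-3,5-dione
Conditions: B2O3 (0.7 equiv), B(OBu)3 (4 equiv), n-BuNH2 (0.4 equiv), EtOAc, 75 °C; then 0.4 M HCl, 60 °C
Reagents that add atoms: none
Why: Boron-templated double Claisen–Schmidt (Pabon) condensation, in which chelation of 2 as its boron enolate blocks the central carbon so that both methyl groups condense with 1 to give the all-E curcuminoid, with no stereocentre formed.

**Step 2**
Reactants: 4 3,5-bis(benzyloxy)benzaldehyde; 5 (triphenylphosphoranylidene)acetaldehyde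
Product: 6 (2E)-3-[3,5-bis(benzyloxy)phenyl]prop-2-enal
Conditions: toluene, 80 °C
Reagents that add atoms: none
Why: Wittig olefination with the stabilised formylmethylene ylide gives the E-enal selectively, with no stereocentre formed.

**Step 3**
Reactants: 3 (1E,6E)-1,7-bis[4-(benzyloxy)phenyl]hepta-1,6-diene-3,5-dione (1.5 equiv); 6 (2E)-3-[3,5-bis(benzyloxy)phenyl]prop-2-enal
Product: 7 methyl (3R,4R,9E)-3-[3,5-bis(benzyloxy)phenyl]-4,10-bis[4-(benzyloxy)phenyl]-6,8-dioxodec-9-enoate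
Conditions: cis-2-mesityl-5a,10b-dihydro-4H,6H-indeno[2,1-b][1,2,4]triazolo[4,3-d][1,4]oxazin-2-ium chloride (10 mol %, of the handedness that delivers the (3R,4R) adduct), NaOAc (0.3 equiv), MeOH (5 equiv), THF, 23 °C
Reagents that add atoms: methanol (CO)
Why: N-heterocyclic-carbene homoenolate (conjugate umpolung) Michael addition followed by redox esterification, in which the Breslow intermediate of 6 adds through its β-carbon to one enone terminus of the symmetric, largely enolised 3 (whose enolised β-diketone carbonyl should resist the usual follow-up aldol), the acyl azolium is methanolysed, and the chiral triazolium sets C3 and C4 together in the syn (3R,4R) sense known from trans-selective enal–chalcone annulations.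

**Step 4**
Reactants: 7 methyl (3R,4R,9E)-3-[3,5-bis(benzyloxy)phenyl]-4,10-bis[4-(benzyloxy)phenyl]-6,8-dioxodec-9-enoate
Product: 10 (1R,5S,6S,7S)-6-[3,5-bis(benzyloxy)phenyl]-7-[4-(benzyloxy)phenyl]-4-{(E)-2-[4-(benzyloxy)phenyl]ethenyl}bicyclo[3.2.1]oct-3-ene-2,8-dione, via acylcyclopentanone triketone 8 (not isolated), via bridged ketol 9 (not isolated)
Conditions: LiN(i-Pr)2 (2.3 equiv), THF, −78 → 0 °C; then AcOH (4 equiv), piperidine (0.3 equiv), DMSO–H2O (9:1), 45 °C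
Reagents that add atoms: none
Why: Proposed new method: the β-diketone dianion is C-acylated at its γ-carbon by the ester (Harris-type dianion Claisen, 5-exo, driven by deprotonation of triketone 8), and after buffering, the keto tautomer of 8 (the only form in which the future bridgehead is sp3) undergoes amine/acid-catalysed bridging aldol from the cyclopentanone α′-carbon onto the styryl ketone and E1cB dehydration of ketol 9, the closest precedents being Hajos-type bridged ketol formation from 2-(3-oxoalkyl)cyclopentane-1,3-diones and polyketide triketone aldol folding, with the new bond formed anti to the adjacent 3,5-bis(benzyloxy)phenyl group so that this aryl ends exo, the other endo, and both bridgeheads are fixed.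

**Step 5**
Reactants: 10 (1R,5S,6S,7S)-6-[3,5-bis(benzyloxy)phenyl]-7-[4-(benzyloxy)phenyl]-4-{(E)-2-[4-(benzyloxy)phenyl]ethenyl}bicyclo[3.2.1]oct-3-ene-2,8-dione
Product: 11 (1R,5S,6S,7S)-6-(3,5-dihydroxyphenyl)-7-(4-hydroxyphenyl)-4-[(E)-2-(4-hydroxyphenyl)ethenyl]bicyclo[3.2.1]oct-3-ene-2,8-dione
Conditions: BCl3 (8 equiv), C6HMe5 (12 equiv), CH2Cl2, −78 °C; then H2O
Reagents that add atoms: none
Why: Lewis-acid debenzylation with pentamethylbenzene as a non-basic benzyl-cation scavenger (Friedel–Crafts trapping) frees the four phenols at low temperature without touching the alkenes, and the four stereocentres cannot epimerise because the bridgeheads are non-enolisable and C6/C7 are not α to a carbonyl.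

**Compound list**
1 | 4-(benzyloxy)benzaldehyde | O=Cc1ccc(OCc2ccccc2)cc1 | starting material
2 | pentane-2,4-dione | CC(=O)CC(C)=O | starting material
3 | (1E,6E)-1,7-bis[4-(benzyloxy)phenyl]hepta-1,6-diene-3,5-dione | O=C(/C=C/c1ccc(OCc2ccccc2)cc1)CC(=O)/C=C/c1ccc(OCc2ccccc2)cc1 | intermediate
4 | 3,5-bis(benzyloxy)benzaldehyde | O=Cc1cc(OCc2ccccc2)cc(OCc2ccccc2)c1 | starting material
5 | (triphenylphosphoranylidene)acetaldehyde | O=CC=P(c1ccccc1)(c1ccccc1)c1ccccc1 | starting material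
6 | (2E)-3-[3,5-bis(benzyloxy)phenyl]prop-2-enal | O=C/C=C/c1cc(OCc2ccccc2)cc(OCc2ccccc2)c1 | intermediate
7 | methyl (3R,4R,9E)-3-[3,5-bis(benzyloxy)phenyl]-4,10-bis[4-(benzyloxy)phenyl]-6,8-dioxodec-9-enoate | COC(=O)C[C@@H](c1cc(OCc2ccccc2)cc(OCc2ccccc2)c1)[C@H](c1ccc(OCc2ccccc2)cc1)CC(=O)CC(=O)/C=C/c1ccc(OCc2ccccc2)cc1 | intermediate
8 | (3S,4R)-4-[3,5-bis(benzyloxy)phenyl]-3-[4-(benzyloxy)phenyl]-2-{(4E)-5-[4-(benzyloxy)phenyl]-3-oxopent-4-enoyl}cyclopentan-1-one (C2 epimerisable, largely enolised) | O=C1C[C@@H](c2cc(OCc3ccccc3)cc(OCc3ccccc3)c2)[C@H](c2ccc(OCc3ccccc3)cc2)C1C(=O)CC(=O)/C=C/c1ccc(OCc2ccccc2)cc1 | intermediate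
9 | (1R,5S,6S,7S)-6-[3,5-bis(benzyloxy)phenyl]-7-[4-(benzyloxy)phenyl]-4-{(E)-2-[4-(benzyloxy)phenyl]ethenyl}-4-hydroxybicyclo[3.2.1]octane-2,8-dione (configuration at C4 not controlled) | O=C1CC(O)(/C=C/c2ccc(OCc3ccccc3)cc2)[C@H]2C(=O)[C@@H]1[C@@H](c1ccc(OCc3ccccc3)cc1)[C@@H]2c1cc(OCc2ccccc2)cc(OCc2ccccc2)c1 | intermediate
10 | (1R,5S,6S,7S)-6-[3,5-bis(benzyloxy)phenyl]-7-[4-(benzyloxy)phenyl]-4-{(E)-2-[4-(benzyloxy)phenyl]ethenyl}bicyclo[3.2.1]oct-3-ene-2,8-dione | O=C1C=C(/C=C/c2ccc(OCc3ccccc3)cc2)[C@H]2C(=O)[C@@H]1[C@@H](c1ccc(OCc3ccccc3)cc1)[C@@H]2c1cc(OCc2ccccc2)cc(OCc2ccccc2)c1 | intermediate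
11 | (1R,5S,6S,7S)-6-(3,5-dihydroxyphenyl)-7-(4-hydroxyphenyl)-4-[(E)-2-(4-hydroxyphenyl)ethenyl]bicyclo[3.2.1]oct-3-ene-2,8-dione | O=C1C=C(/C=C/c2ccc(O)cc2)[C@H]2C(=O)[C@@H]1[C@@H](c1ccc(O)cc1)[C@@H]2c1cc(O)cc(O)c1 | target

**Totals**
Total step count: 5. Longest linear sequence: 4 (steps 1, 3, 4, 5).

**Steps most likely to fail**

Step 4 is the most exposed. The Claisen stage is ordinary, but the bridging aldol needs the minor keto tautomer of 8; its competitors are O-cyclisation to a fused 4-pyranone and closure on the wrong face.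

Step 3 is second. The acidic enol of 3 may quench the carbene or react slowly, a second addition to 7 is possible, and the syn sense and ee rest on analogy with chalcones. The fallback masks the diketone as a neutral, more electrophilic chelate. It sets out from 3: BF3·OEt2 (CH2Cl2, 23 °C) gives the difluoroboron complex F1. The same triazolium/NaOAc/MeOH addition of 6 gives the chelated Michael adduct F2. Aqueous Na2C2O4 in MeOH at 60 °C removes boron and comes back to the route at 7.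

Step 5 is third. The non-enolisable bridging diketone may suffer retro-Claisen opening, or the exo resorcinol ring may close onto the C8 ketone under the Lewis acid. The fallback removes the benzyl groups before the rings exist and carries fluoride-labile silyl ethers instead. It sets out from 7: BCl3/C6HMe5 (CH2Cl2, −78 °C) gives the tetraphenol ester F3, and t-BuMe2SiCl/imidazole (DMF) gives the tetrakis(silyl ether) F4. The same one-flask Claisen/aldol sequence then runs through the silylated triketone F5 and the silylated bridged ketol F6 to the silylated bicycle F7. HF·pyridine (THF, 0 °C) comes back to the route at 11.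

**Further compounds**
F1 | step 3 | 4,6-bis{(E)-2-[4-(benzyloxy)phenyl]ethenyl}-2,2-difluoro-2H-1,3,2-dioxaborinin-1-ium-2-uide | F[B-]1(F)OC(/C=C/c2ccc(OCc3ccccc3)cc2)=CC(/C=C/c2ccc(OCc3ccccc3)cc2)=[O+]1
F2 | step 3 | methyl (3R,4R)-3-[3,5-bis(benzyloxy)phenyl]-4-[4-(benzyloxy)phenyl]-5-(6-{(E)-2-[4-(benzyloxy)phenyl]ethenyl}-2,2-difluoro-2H-1,3,2-dioxaborinin-1-ium-2-uid-4-yl)pentanoate | COC(=O)C[C@@H](c1cc(OCc2ccccc2)cc(OCc2ccccc2)c1)[C@H](c1ccc(OCc2ccccc2)cc1)CC1=CC(/C=C/c2ccc(OCc3ccccc3)cc2)=[O+][B-](F)(F)O1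
F3 | step 5 | methyl (3R,4R,9E)-3-(3,5-dihydroxyphenyl)-4,10-bis(4-hydroxyphenyl)-6,8-dioxodec-9-enoate | COC(=O)C[C@@H](c1cc(O)cc(O)c1)[C@H](c1ccc(O)cc1)CC(=O)CC(=O)/C=C/c1ccc(O)cc1
F4 | step 5 | methyl (3R,4R,9E)-3-{3,5-bis[(tert-butyldimethylsilyl)oxy]phenyl}-4,10-bis{4-[(tert-butyldimethylsilyl)oxy]phenyl}-6,8-dioxodec-9-enoate | COC(=O)C[C@@H](c1cc(O[Si](C)(C)C(C)(C)C)cc(O[Si](C)(C)C(C)(C)C)c1)[C@H](c1ccc(O[Si](C)(C)C(C)(C)C)cc1)CC(=O)CC(=O)/C=C/c1ccc(O[Si](C)(C)C(C)(C)C)cc1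
F5 | step 5 | (3S,4R)-4-{3,5-bis[(tert-butyldimethylsilyl)oxy]phenyl}-3-{4-[(tert-butyldimethylsilyl)oxy]phenyl}-2-[(4E)-5-{4-[(tert-butyldimethylsilyl)oxy]phenyl}-3-oxopent-4-enoyl]cyclopentan-1-one | O=C1C[C@@H](c2cc(O[Si](C)(C)C(C)(C)C)cc(O[Si](C)(C)C(C)(C)C)c2)[C@H](c2ccc(O[Si](C)(C)C(C)(C)C)cc2)C1C(=O)CC(=O)/C=C/c1ccc(O[Si](C)(C)C(C)(C)C)cc1
F6 | step 5 | (1R,5S,6S,7S)-6-{3,5-bis[(tert-butyldimethylsilyl)oxy]phenyl}-7-{4-[(tert-butyldimethylsilyl)oxy]phenyl}-4-[(E)-2-{4-[(tert-butyldimethylsilyl)oxy]phenyl}ethenyl]-4-hydroxybicyclo[3.2.1]octane-2,8-dione | O=C1CC(O)(/C=C/c2ccc(O[Si](C)(C)C(C)(C)C)cc2)[C@H]2C(=O)[C@@H]1[C@@H](c1ccc(O[Si](C)(C)C(C)(C)C)cc1)[C@@H]2c1cc(O[Si](C)(C)C(C)(C)C)cc(O[Si](C)(C)C(C)(C)C)c1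
F7 | step 5 | (1R,5S,6S,7S)-6-{3,5-bis[(tert-butyldimethylsilyl)oxy]phenyl}-7-{4-[(tert-butyldimethylsilyl)oxy]phenyl}-4-[(E)-2-{4-[(tert-butyldimethylsilyl)oxy]phenyl}ethenyl]bicyclo[3.2.1]oct-3-ene-2,8-dione | O=C1C=C(/C=C/c2ccc(O[Si](C)(C)C(C)(C)C)cc2)[C@H]2C(=O)[C@@H]1[C@@H](c1ccc(O[Si](C)(C)C(C)(C)C)cc1)[C@@H]2c1cc(O[Si](C)(C)C(C)(C)C)cc(O[Si](C)(C)C(C)(C)C)c1
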